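## Structural features

The target is a C25 cheilanthane-type ether. Rings A (C1–C5, C10), B (C5–C10) and C (C8, C9, C11–C14) form a trans-anti-trans perhydrophenanthrene, and an eight-membered cyclic ether, ring D (O, C13, C14, C15, C16, C17, C18, C19), is fused to it across C13–C14. Ring D contains a Z trisubstituted alkene, C17(CH3)=C18, and its oxygen links the allylic methylene C19 to the fully substituted C13. There are seven stereocentres in three contiguous groups: C5/C6 (5α-H, equatorial 6α-OH), C8/C9/C10 (8β-CH3, 9α-H, 10β-CH3) and C13/C14 (13β-CH3, 13α-O, 14α-H). C8, C10 and C13 are quaternary with three syn-axial β-methyl groups, and O13 and C15 are trans-diequatorial on ring C. The ether is both tertiary (C13) and allylic (C19), so either C–O bond can ionise under strong acid; the alkene and the free 6α-alcohol limit late redox chemistry. The real difficulty is closing a medium ring onto a hindered tertiary carbinol oxygen beside C14 (flanked by quaternary C8 and C13) with fixed Z geometry, where any allyl-electrophile closure can form a six-membered ring at C17 instead of the eight-membered ring at C19. The key step exploits the unit O13–C19H2–C18H=C17(CH3): C19 is a formaldehyde-level carbon bonded only to O13 and C18, and C17 is tertiary. The C18–C19 bond can therefore be made by attack of a C17=C18 vinylsilane on an O13-bound CH2 cation.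

## Logic of the disconnections

**17 ⇒ 15 (through 16).** The C18–C19 bond of ring D is cut, and the 6α-OH is traced back to a second MEM ether. Cutting here turns C19 into the CH2 of a MEM group on O13 and C18 into the silicon-bearing carbon of a Z vinylsilane. This removes the medium ring and the 6- versus 8-membered ambiguity, and it stores the alkene geometry in an acyclic, separately made unit. The forward step must generate the O13=CH2 oxocarbenium ion from a tertiary alkyl MEM ether and have it trapped at C18 before the C13–O bond ionises.

**15 ⇒ 14 ⇒ 12 + 7.** The C15–C16 bond is cut after a phenylsulfonyl group is placed on C15. The side chain then comes from the four-carbon allylic bromide 7, and the tricycle 12 carries only a CH2SO2Ph group on C14. The forward steps need SN2 alkylation of a hindered α-sulfonyl carbanion without SN2′ attack, then reductive C–S cleavage that leaves the vinylsilane and both acetals intact.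

**12 ⇒ 11.** The two O–CH2 bonds of the MEM groups are cut. The group on O13 is the source of C19 and the group on O6 is protection that the key step removes, so no separate deprotection is needed. The forward step must alkylate a hindered tertiary alcohol.

**11 ⇒ 10.** The C8–C14 bond is cut, which opens ring C and removes the C8 and C14 stereocentres. This leads back to a bicyclic labdane with an exocyclic C8=C17 alkene as radical precursor and a C14=C15 vinyl sulfone as acceptor; C13 already holds its oxygen and methyl in the required configuration. The forward step must create a quaternary centre next to C9 and a tertiary centre next to C13 with trans B/C fusion and an equatorial C15.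

**10 ⇒ 8 + 9.** The C14=C15 alkene is cut. The gain is a purchasable diol 8, which supplies rings A and B, the 6α-OH and the C5, C6, C9, C10 and C13 stereocentres, and the sulfone 9. The forward step must engage only the monosubstituted alkene of 8.

**7 ⇒ 6 ⇒ 3 ⇒ 1.** The C–Br, C–Si, C–I and C2–CH3 bonds are cut in turn. The Z relationship between silicon and the CH2X group goes back to an anti-carbometallation of 1, where chelation by the alkoxide fixes the geometry. The forward steps must keep that geometry through halogen–metal exchange.

## Other disconnections considered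

**Alternative 1:** Cut C17=C18 and close ring D by ring-closing metathesis of diene A1 (the 13-O-allyl ether with a 3-methylbut-3-enyl chain on C14). This is the first plan that comes to mind. It is set aside for three reasons.
- A1 needs a Williamson allylation of the hindered tertiary C13 alkoxide while the more reactive 6α-OH is masked and later unmasked, which adds two operations.
- The metathesis must join a 1,1-disubstituted alkene into a trisubstituted alkene within a strained eight-membered ring. That process is reversible, so ring-opening oligomerisation competes under thermodynamic control.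
- In the chosen closure, loss of silicon makes C18–C19 formation irreversible.

**Alternative 2:** Cut C4–C5, C9–C10, C8–C14 and C13–O in one cationic cascade: acid-initiated polycyclisation of (2Z,6E,10E,14E)-geranylfarnesol A2, with the C19 hydroxyl as terminator, to the 6-deoxy tetracycle A3. This is set aside for three reasons.
- The terminating event is capture of the C13 cation through an eight-membered transition state. It must outrun E1 proton loss from C12, C14 or the C13 methyl group, which needs no ring formation.
- A2 is achiral, so the absolute configuration would rest entirely on a chiral acid.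
- A3 lacks the 6α-OH, and C6 is an unactivated methylene with no directing group nearby.
The chosen plan takes five stereocentres and the C6 oxygen from 8 and closes ring D with a built-in regiochemical bias.

**Alternative 3:** Cut O–C19 and close ring D by zerovalent-palladium-catalysed allylic etherification (Tsuji–Trost) of the 13-hydroxy allylic carbonate A4. Ionisation of A4 gives an allyl unit spanning C17–C19. Attack of O13 at C17 closes the six-membered vinyl tetrahydropyran A5 in a 6-exo mode, which is kinetically favoured over eight-membered closure at C19. Syn–anti isomerisation of the allyl unit would also erode the Z geometry. In the chosen plan silicon fixes both the site of bond formation (C18) and the alkene geometry.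

Key step: step 9

Assumption: (+)-larixol (8) is treated as a purchasable labdane diol of 13S configuration (6α-hydroxy-13-epi-manool), the configuration required at C13 of the target.

## Route

Step 1
Reactants: 1 prop-2-yn-1-ol
Product: 3 (Z)-3-iodo-2-methylprop-2-en-1-ol, via alkenylmagnesium alkoxide 2 (not isolated)
Conditions: MeMgBr (2.5 equiv), CuI (10 mol%), THF, −10 → 23 °C; then I2 (1.2 equiv), −10 °C; aq. NH4Cl/Na2S2O3
Reagents that add atoms: methylmagnesium bromide, C[Mg]Br; iodine, II
Why: Copper-catalysed anti-carbomagnesiation of a propargylic alcohol: the magnesium alkoxide directs methyl to C2 and holds magnesium on C3 cis to the CH2O group in a five-membered chelate (2), and iodinolysis with retention gives the Z iodide.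

Step 2
Reactants: 3 (Z)-3-iodo-2-methylprop-2-en-1-ol
Product: 6 (Z)-2-methyl-3-(trimethylsilyl)prop-2-en-1-ol, via dilithio species 4 (not isolated), via bis-silyl ether 5 (not isolated)
Conditions: t-BuLi (3.1 equiv), Et2O, −78 °C; Me3SiCl (2.5 equiv), −78 → 0 °C; then K2CO3 (cat.), MeOH, 0 °C
Reagents that add atoms: chlorotrimethylsilane, C[Si](C)(C)Cl
Why: Deprotonation and iodine–lithium exchange proceed with retention of alkene geometry, and the vinyllithium is silylated on carbon; mild methanolysis removes only the O-silyl group of 5, leaving silicon cis to the CH2OH group.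

Step 3
Reactants: 6 (Z)-2-methyl-3-(trimethylsilyl)prop-2-en-1-ol
Product: 7 (Z)-(3-bromo-2-methylprop-1-en-1-yl)trimethylsilane
Conditions: CBr4 (1.2 equiv), PPh3 (1.25 equiv), CH2Cl2, 0 °C
Reagents that add atoms: carbon tetrabromide, BrC(Br)(Br)Br
Why: Appel bromination of a primary allylic alcohol under neutral conditions, which should avoid protodesilylation and allylic transposition.

Step 4
Reactants: 8 (+)-larixol [(13S)-labda-8(17),14-diene-6α,13-diol]; 9 phenyl vinyl sulfone
Product: 10 (13S,14E)-15-(phenylsulfonyl)labda-8(17),14-diene-6α,13-diol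
Conditions: second-generation Hoveyda–Grubbs catalyst RuCl2(H2IMes)(=CH-C6H4-2-O-i-Pr) (7.5 mol%), 9 (3 equiv), CH2Cl2, 40 °C
Reagents that add atoms: none
Why: Olefin cross-metathesis: the monosubstituted C14=C15 alkene of the unprotected tertiary allylic alcohol should react while the 1,1-disubstituted C8=C17 methylene stays inert to the ruthenium carbene; the electron-poor partner does not homodimerise and should give the E alkene.

Step 5
Reactants: 10 (13S,14E)-15-(phenylsulfonyl)labda-8(17),14-diene-6α,13-diol
Product: 11 tricyclic sulfone diol [rings A/B/C trans-anti-trans; 4,4,8β,10β,13β-pentamethyl; 6α-OH; 13α-OH; 14β-CH2SO2Ph; 5α-H, 9α-H, 14α-H]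
Conditions: Fe(acac)3 (0.3 equiv), PhSiH3 (2.5 equiv), EtOH/HOCH2CH2OH 5:1 (0.02 M, degassed), 60 °C
Reagents that add atoms: none
Why: Hydrogen-atom-transfer-initiated reductive olefin coupling (intramolecular Giese addition): an iron hydride delivers H• to C17 of the electron-rich exocyclic alkene, the tertiary C8 radical adds 6-exo-trig to C14 of the vinyl sulfone, and the α-sulfonyl radical is reduced and protonated by ethanol. The new C8–C14 bond should form on the α (equatorial) side of C8 because the β-axial approach is blocked by the C10 methyl group, giving the trans B/C fusion with 8β-CH3; a chair transition state with the sulfonylvinyl terminus equatorial should give 14α-H. C13 is not touched.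

Step 6
Reactants: 11 tricyclic sulfone diol
Product: 12 6α,13α-bis-O-(2-methoxyethoxymethyl) ether of 11
Conditions: MEMCl (6 equiv), i-Pr2NEt (8 equiv), ClCH2CH2Cl, 60 °C
Reagents that add atoms: 2-methoxyethoxymethyl chloride, COCCOCCl
Why: Alkylation of both hydroxyls by the α-chloro ether through its oxocarbenium ion; the hindered but equatorial tertiary C13 alcohol needs excess reagent and heat, and the sulfone is inert to the amine base.

Step 7
Reactants: 12 bis-MEM ether; 7 (Z)-(3-bromo-2-methylprop-1-en-1-yl)trimethylsilane
Product: 14 bis-MEM sulfone bearing the (Z)-2-methyl-3-(trimethylsilyl)prop-2-enyl group on C15 (C15 epimers), via C15-lithiated sulfone 13 (not isolated)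
Conditions: n-BuLi (1.1 equiv), THF, −78 °C; then 7 (1.5 equiv), −78 → −20 °C
Reagents that add atoms: none
Why: Alkylation of an α-sulfonyl carbanion by a primary allylic bromide (the C–C bond-forming half of a Julia-type fragment coupling); SN2 attack at CH2Br is favoured over SN2′ attack at the silicon-bearing carbon, the alkene geometry is not touched, and the C15 configuration is irrelevant because the sulfone is removed next.

Step 8
Reactants: 14 alkylated bis-MEM sulfone
Product: 15 Z-vinylsilane bis-MEM ether [tricycle with 14β-((Z)-3-methyl-4-(trimethylsilyl)but-3-enyl); 6α-OMEM; 13α-OMEM]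
Conditions: Na(Hg) (6% Na, 8 equiv), Na2HPO4 (6 equiv), MeOH/THF 3:1, −20 → 0 °C
Reagents that add atoms: none
Why: Reductive desulfonylation by single-electron transfer from sodium amalgam in buffered methanol; the sulfone is homoallylic, so no allylic scrambling is expected, and vinylsilane and acetals are inert.

Step 9
Reactants: 15 Z-vinylsilane bis-MEM ether
Product: 17 (17Z)-13α,19-epoxycheilanth-17-en-6α-ol (target), via 6-O-chloromethyl ether 16 (not isolated)
Conditions: SnCl4 (3 equiv), 2,6-di-tert-butyl-4-methylpyridine (1 equiv), CH2Cl2 (0.003 M), −40 → −20 °C; then sat. aq. NaHCO3, 23 °C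
Reagents that add atoms: none
Why: This is a vinylsilane-terminated oxocarbenium (Prins-type) cyclization of a MEM ether, the known acetal-initiated route to allylically unsaturated oxacycles. SnCl4, chelated by the two oxygens of each methoxyethoxy unit, cleaves the distal CH2–O bond and gives the O-methylene oxocarbenium ion on O13 (and the chloromethyl ether on O6). C18 attacks this carbon ipso to silicon because only that mode places the charge on C17, which is tertiary and β to silicon; attack at C17 would give a seven-membered ring and a secondary α-silyl cation. Ring D therefore closes in the 8-endo mode with respect to the vinylsilane, with both alkene carbons inside the ring. Loss of the silyl group from the β-silyl cation is faster than C17–C18 rotation, so C19 replaces silicon with retention and the Z geometry of 15 becomes the ring Z alkene. No stereocentre is formed; the trans-diequatorial (gauche) O13 and C15 substituents on the chair of ring C, together with the Z alkene, hold C18 and C19 within bonding distance. The selectivity needed is cyclization ahead of ionisation of the tertiary C13–O bond and of protodesilylation; the high electrophilicity of the H2C=O+ unit, low temperature, high dilution and the hindered pyridine base are meant to secure it. The O6 chloromethyl ether 16 has no π-nucleophile within reach and is hydrolysed on basic work-up to the free 6α-alcohol.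

## Compound list

1 | prop-2-yn-1-ol | C#CCO | starting material
2 | bromomagnesium (Z)-3-(bromomagnesio)-2-methylprop-2-en-1-olate | Br[Mg]/C=C(/C)CO[Mg]Br | intermediate
3 | (Z)-3-iodo-2-methylprop-2-en-1-ol | I/C=C(/C)CO | intermediate
4 | lithium (Z)-3-lithio-2-methylprop-2-en-1-olate | [Li]/C=C(/C)CO[Li] | intermediate
5 | trimethyl{[(Z)-2-methyl-3-(trimethylsilyl)prop-2-en-1-yl]oxy}silane | C[Si](C)(C)/C=C(/C)CO[Si](C)(C)C | intermediate
6 | (Z)-2-methyl-3-(trimethylsilyl)prop-2-en-1-ol | C[Si](C)(C)/C=C(/C)CO | intermediate
7 | (Z)-(3-bromo-2-methylprop-1-en-1-yl)trimethylsilane | C[Si](C)(C)/C=C(/C)CBr | intermediate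
8 | (+)-larixol, (13S)-labda-8(17),14-diene-6α,13-diol | C=C[C@@](C)(O)CC[C@@H]1[C@@]2(C)CCCC(C)(C)[C@@H]2[C@@H](O)CC1=C | starting material
9 | phenyl vinyl sulfone | C=CS(=O)(=O)c1ccccc1 | starting material
10 | (13S,14E)-15-(phenylsulfonyl)labda-8(17),14-diene-6α,13-diol | O=S(=O)(/C=C/[C@@](C)(O)CC[C@@H]1[C@@]2(C)CCCC(C)(C)[C@@H]2[C@@H](O)CC1=C)c1ccccc1 | intermediate
11 | tricyclic sulfone diol (6α-OH, 13α-OH, 8β/10β/13β-CH3, 14β-CH2SO2Ph, 14α-H) | O[C@@]2(C)CC[C@@H]3[C@@]4(C)CCCC(C)(C)[C@@H]4[C@@H](O)C[C@@]3(C)[C@@H]2CS(=O)(=O)c1ccccc1 | intermediate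
12 | 6α,13α-bis-O-MEM ether of 11 | COCCOCO[C@@]2(C)CC[C@@H]3[C@@]4(C)CCCC(C)(C)[C@@H]4[C@@H](OCOCCOC)C[C@@]3(C)[C@@H]2CS(=O)(=O)c1ccccc1 | intermediate
13 | C15-lithiated derivative of 12 | COCCOCO[C@@]2(C)CC[C@@H]3[C@@]4(C)CCCC(C)(C)[C@@H]4[C@@H](OCOCCOC)C[C@@]3(C)[C@@H]2C([Li])S(=O)(=O)c1ccccc1 | intermediate
14 | bis-MEM sulfone alkylated at C15 with the (Z)-2-methyl-3-(trimethylsilyl)prop-2-enyl group (C15 epimers) | COCCOCO[C@@]2(C)CC[C@@H]3[C@@]4(C)CCCC(C)(C)[C@@H]4[C@@H](OCOCCOC)C[C@@]3(C)[C@@H]2C(CC(\C)=C/[Si](C)(C)C)S(=O)(=O)c1ccccc1 | intermediate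
15 | Z-vinylsilane bis-MEM ether (14β-[(Z)-3-methyl-4-(trimethylsilyl)but-3-enyl]; 6α- and 13α-OMEM) | COCCOCO[C@@]2(C)CC[C@@H]3[C@@]4(C)CCCC(C)(C)[C@@H]4[C@@H](OCOCCOC)C[C@@]3(C)[C@@H]2CCC(\C)=C/[Si](C)(C)C | intermediate
16 | 6-O-chloromethyl ether of 17 | C/C1=C/CO[C@@]2(C)CC[C@@H]3[C@@]4(C)CCCC(C)(C)[C@@H]4[C@@H](OCCl)C[C@@]3(C)[C@@H]2CC1 | intermediate
17 | (17Z)-13α,19-epoxycheilanth-17-en-6α-ol, CNP0179324.1 | C/C1=C/CO[C@@]2(C)CC[C@@H]3[C@@]4(C)CCCC(C)(C)[C@@H]4[C@@H](O)C[C@@]3(C)[C@@H]2CC1 | target

## Step count and least certain steps

Total step count: 9. Longest linear sequence: 6 steps (8 → 17 through steps 4–9; the branch 1 → 7 → 17 through steps 1, 2, 3, 7, 8, 9 is also 6).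

**Step 9 (key step).** What may go wrong:
- heterolysis of the tertiary C13–O bond of the oxocarbenium ion (loss of formaldehyde, then E1 elimination in ring C) may outpace the entropically demanding eight-membered closure;
- protodesilylation of the vinylsilane by adventitious HCl;
- intermolecular alkylation by the O6 oxocarbenium ion if the dilution is insufficient.

Fallback (ring-closing metathesis at C17=C18 in place of C18–C19 bond formation): it sets out from 11. Selective silylation of the secondary 6α-OH (TBSOTf, 2,6-lutidine, CH2Cl2, −78 °C) would give the 6-O-TBS sulfone F1. Double deprotonation (LDA, 2.2 equiv, THF, −78 °C) and C-alkylation with 3-bromo-2-methylpropene would give the methallylated sulfone F2. Na(Hg)/Na2HPO4 in MeOH would give the 13-hydroxy alkene F3. KH and allyl bromide in THF would give the 13-O-allyl diene F4. Second-generation Grubbs catalyst in dilute CH2Cl2 at 40 °C would close ring D to the 6-O-TBS oxocene F5. Bu4NF in THF would return to the route at 17.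

**Step 5.** What may go wrong:
- poor facial control at C14 in the radical addition, with the sulfonylmethyl group ending up axial;
- premature reduction of the C8 radical before cyclization, because bond formation between two heavily substituted carbons is slow.

Fallback (C14 set by directed hydrogenation instead of by the cyclization transition state): it sets out from 10. If the cyclization delivers the C14-epimeric sulfone diol F6, trianion formation (LDA, 3.3 equiv) and PhSeCl would give the α-phenylselenyl sulfone F7. H2O2 would trigger selenoxide syn-elimination to the exocyclic C14=C15 vinyl sulfone F8 (mixture of alkene isomers), which erases C14. Hydrogenation with [Ir(cod)(PCy3)(py)]PF6 and H2 in CH2Cl2, directed by the 13α-OH to the α-face of C14, would return to the route at 11.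

**Step 4.** What may go wrong: slow productive metathesis between a hindered tertiary allylic alcohol and an electron-poor sulfone, so that the ruthenium carbene decomposes before conversion is complete.

Fallback (a reactive boron partner first, sulfone introduced afterwards): it sets out from 8. Cross-metathesis with vinylboronic acid pinacol ester (same catalyst) would give the (E)-alkenylboronate F9. Chan–Lam-type coupling with PhSO2Na mediated by Cu(OAc)2 (divalent copper) under air in DMSO would return to the route at 10.

## Further compounds

F1 | step 9 | 6-O-TBS ether of 11 | O[C@@]2(C)CC[C@@H]3[C@@]4(C)CCCC(C)(C)[C@@H]4[C@@H](O[Si](C)(C)C(C)(C)C)C[C@@]3(C)[C@@H]2CS(=O)(=O)c1ccccc1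
F2 | step 9 | 6-O-TBS sulfone methallylated at C15 (C15 epimers) | O[C@@]2(C)CC[C@@H]3[C@@]4(C)CCCC(C)(C)[C@@H]4[C@@H](O[Si](C)(C)C(C)(C)C)C[C@@]3(C)[C@@H]2C(CC(C)=C)S(=O)(=O)c1ccccc1
F3 | step 9 | 6-O-TBS 13-hydroxy tricycle with 14β-(3-methylbut-3-enyl) | O[C@@]2(C)CC[C@@H]3[C@@]4(C)CCCC(C)(C)[C@@H]4[C@@H](O[Si](C)(C)C(C)(C)C)C[C@@]3(C)[C@@H]2CCC(C)=C
F4 | step 9 | 13-O-allyl 6-O-TBS diene | C=CCO[C@@]2(C)CC[C@@H]3[C@@]4(C)CCCC(C)(C)[C@@H]4[C@@H](O[Si](C)(C)C(C)(C)C)C[C@@]3(C)[C@@H]2CCC(C)=C
F5 | step 9 | 6-O-TBS ether of 17 | C/C1=C/CO[C@@]2(C)CC[C@@H]3[C@@]4(C)CCCC(C)(C)[C@@H]4[C@@H](O[Si](C)(C)C(C)(C)C)C[C@@]3(C)[C@@H]2CC1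
F6 | step 5 | C14 epimer of 11 (14α-CH2SO2Ph) | O[C@@]2(C)CC[C@@H]3[C@@]4(C)CCCC(C)(C)[C@@H]4[C@@H](O)C[C@@]3(C)[C@H]2CS(=O)(=O)c1ccccc1
F7 | step 5 | C15 phenylselenyl derivative of F6 | O[C@@]2(C)CC[C@@H]3[C@@]4(C)CCCC(C)(C)[C@@H]4[C@@H](O)C[C@@]3(C)[C@H]2C([Se]c1ccccc1)S(=O)(=O)c1ccccc1
F8 | step 5 | exocyclic C14=C15 vinyl sulfone diol | O[C@@]2(C)CC[C@@H]3[C@@]4(C)CCCC(C)(C)[C@@H]4[C@@H](O)C[C@@]3(C)C2=CS(=O)(=O)c1ccccc1
F9 | step 4 | (13S,14E)-15-(pinacolatoboryl)labda-8(17),14-diene-6α,13-diol | CC1(C)OB(/C=C/[C@@](C)(O)CC[C@@H]2[C@@]3(C)CCCC(C)(C)[C@@H]3[C@@H](O)CC2=C)OC1(C)C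
A1 | alternative 1 | 13-O-allyl ether of the 6α,13α-diol with 14β-(3-methylbut-3-enyl) | C=CCO[C@@]2(C)CC[C@@H]3[C@@]4(C)CCCC(C)(C)[C@@H]4[C@@H](O)C[C@@]3(C)[C@@H]2CCC(C)=C
A2 | alternative 2 | (2Z,6E,10E,14E)-3,7,11,15,19-pentamethylicosa-2,6,10,14,18-pentaen-1-ol | OC/C=C(C)\CC/C=C(C)/CC/C=C(C)/CC/C=C(C)/CCC=C(C)C
A3 | alternative 2 | 6-deoxy analogue of 17 | C/C1=C/CO[C@@]2(C)CC[C@@H]3[C@@]4(C)CCCC(C)(C)[C@@H]4CC[C@@]3(C)[C@@H]2CC1
A4 | alternative 3 | (17Z)-6α,13α-dihydroxycheilanth-17-en-19-yl methyl carbonate | O[C@@]2(C)CC[C@@H]3[C@@]4(C)CCCC(C)(C)[C@@H]4[C@@H](O)C[C@@]3(C)[C@@H]2CCC(\C)=C/COC(=O)OC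
A5 | alternative 3 | 13,17-epoxy (2-methyl-2-vinyltetrahydropyran) isomer of 17 | C=CC1(C)O[C@@]2(C)CC[C@@H]3[C@@]4(C)CCCC(C)(C)[C@@H]4[C@@H](O)C[C@@]3(C)[C@@H]2CC1
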